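## The problem

Compound 24 is a 1-aryl-1,2-dihydronaphthalene. Ring A is a fully oxygenated benzene (OMe at C6, OH at C7, OMe at C8) fused to the partly saturated ring B, and ring C, a 4-hydroxy-3,5-dimethoxyphenyl group, sits on C1 directly beside the C8 methoxy group. Ring B carries the difficulty: C1 (a doubly benzylic CH) and C2 (CH–CH3) are adjacent stereocentres, both S, with aryl and methyl cis, and C3 bears a methyl group on a C3=C4 double bond conjugated with ring A. The cis arrangement is probably the less stable one, so C1 has to be set under kinetic control and never equilibrated; a stereocentre at C2 next to a flattened C1 can direct a reagent to the opposite face, which makes C2 the natural carrier of the absolute information. The dihydronaphthalene aromatises easily under oxidative or acidic conditions (erasing both stereocentres), the styrene is electron-rich through the para C7 oxygen, and the two hindered phenols are oxidation-prone; alkene and free phenols should therefore appear late, and hydrogenolysis is excluded at the end. The feature that opens a short route is the position of C2: it is a single carbon, with its methyl group, lying between C1 and C3. Taking it out leaves C1 and C3 as the enol double bond of a 1-aryl-2-indanone, so ring B can be made from a five-membered ring by inserting CH(CH3) into that bond, and the oxygen left on C3 is the handle for the C3 methyl group and the C3=C4 alkene.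

## Retrosynthesis

**24 from 23.** The two phenolic O–H bonds are traced back to O–benzyl bonds in dibenzyl ether 23. Benzyl is the one group that survives Friedel–Crafts acylation, organomagnesium reagents, zinc carbenoids and fluoride. The forward step must remove it without hydrogen, because of the styrene, and without acid damage to the alkene.

**23 from 22 from 20.** The C3–CH3 bond is cut to give enol triflate 22, which comes from ketone 20 through its enolate 21. The neighbouring option, methyl addition to the ketone followed by dehydration, would meet the easy enolisation of a 2-tetralone and an acid step of uncertain regiochemistry. The triflate fixes the double bond at C3=C4 before the methyl group arrives. The forward reaction must enolise toward the benzylic C4 and leave C2–H alone.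

**20 from 18.** Ketone 20 has a hydrogen on C1 and a carbonyl at C3. This is the pattern left when the C1–C3 bond of a cyclopropanol is broken, so 20 is traced back to siloxycyclopropane 18 through free cyclopropanol 19. Building the six-membered ring directly, by Friedel–Crafts closure or conjugate arylation, would have to set C1 and C2 together with no internal guide. Here the bond that breaks is dictated by the stability of a doubly benzylic carbanion at C1. The precursor is a five-membered ring whose three stereocentres collapse to one that matters. The forward step must cleave the internal bond, protonate C1 anti to the methyl group and not epimerise C2.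

**18 from 16 and 17.** The key cut removes C2 by breaking C1–C2 and C2–C3, leaving silyl enol ether 16 and 1,1-diiodoethane 17 as the source of CH(CH3). Ring enlargement of ketone 15 with diazoethane would insert the same carbon, but with no control over which α-bond migrates or over configuration. A [2+1] addition to the enol double bond places the carbon unambiguously and allows a chiral ligand on zinc. Compound 16 is flat and achiral. The forward reaction must distinguish its two faces and give one methyl orientation.

**16 from 15 from 13.** The O–Si bond goes back to 2-indanone 15, whose doubly benzylic α-hydrogen guarantees enolisation toward C1. The carbonyl of 15 is traced to the alkene of indene 13 by epoxidation to 14 and a 1,2-hydride shift. This moves the oxygen from the carbon where the aryl group was introduced to its neighbour, in one operation.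

**13 from 8 and 10.** The C1–aryl bond is cut to indanone 8 and aryl bromide 10, joined through Grignard reagent 11 and tertiary alcohol 12. The alcohol can lose water in only one direction, since its other neighbour is an arene carbon. The addition must outrun enolisation of a hindered, electron-rich ketone.

**8 from 6, 6 from 2 and 3, 2 from 1, 10 from 9.** The aryl–acyl bond of 8 is cut to acid 6 (closed through acid chloride 7). The arene of 6 is symmetric, so only one indanone can form, and it has a methoxy group beside the carbonyl, the group that becomes C8–OMe. Acid 6 is the two-carbon homologue of aldehyde 2, made with Meldrum's acid 3 through 4 and 5. Aldehyde 2 and bromide 10 are the benzyl ethers of syringaldehyde 1 and 4-bromo-2,6-dimethoxyphenol 9.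

## Roads not taken

Alternative 1: The cut runs through the C1–ring C bond and the C2–CH3 bond at once. Forward, the boronate complex of alkenyl boronate A2 and MeLi would meet the aryl palladium species made from ring C triflate A3 with Pd(OAc)2 and a MandyPhos ligand. Methyl migrates from boron to C2 as the aryl group is delivered to C1, giving 1,1-diaryl-2-borylpropane A1.
- Merits: both stereocentres come from one catalytic, ligand-controlled step, and their relative configuration follows from the alkene geometry. On this point the road is better than the chosen plan, which needs two separate events (cyclopropanation and protonation) for the same result.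
- Weak points: β-substituted alkenyl boronates are the hard class for this coupling. Here the β-carbon already carries ring A with two ortho substituents, direct transfer of the alkenyl group competes, and methyl migrates reluctantly.
- After the coupling ring B is still open. The C–B bond must become C2–C3 (olefination at boron with an isopropenyl unit), the acetal must be unmasked and methylenated, and the ring closed by metathesis with the second-generation Grubbs catalyst.
- Comparison: the length is similar, but four or more steps follow the stereo-defining event. The chosen plan sets against it that its key step and the next step deliver ring B with the C3 carbonyl in place.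

Alternative 2: The cut is the C2–C3 bond. Forward, bromine–lithium exchange on bromo diene A5 with t-BuLi gives a C3 alkenyllithium. Under a chiral diamine such as sparteine it would add six-endo to C2 of the neighbouring 1,1-diarylpropene, and protonation of the C1 diarylmethyl-lithium gives A4, which is identical with compound 23.
- Merits: this is the shortest road. One step closes ring B, sets both stereocentres and lands on the penultimate compound of the chosen route. The regiochemistry of addition is electronically secure.
- Weak points: diamine-controlled carbolithiation is established for aryllithium five-exo closures onto simple alkenes, not for a six-endo attack of an alkenyllithium on a trisubstituted diaryl alkene held on a crowded arene.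
- t-BuLi must also coexist with two benzyl ethers (benzylic lithiation, Wittig rearrangement) and four methoxy groups that compete with the diamine for lithium.
- C1 is set by the same kind of substrate-controlled protonation as in the chosen plan, so nothing is gained there.
- Comparison: in step count this road is clearly better. The chosen plan sets against it a key step on the substrate class (aryl-conjugated silyl enol ethers) for which ligand-controlled zinc carbenoid transfer is known, reagents that tolerate benzyl ethers, and a resolution fallback from the same intermediates.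

Alternative 3: The cut is the Diels–Alder pair C1–C2 and C3–C4. Forward, UV light converts 2-benzylbenzaldehyde A7 into its hydroxy-o-quinodimethane, which adds endo to furan-2(5H)-one A8 on a chiral titanium diolate (Ti(OiPr)4 with a TADDOL-type diol), giving all-cis lactone A6.
- Merits: two C–C bonds and four contiguous stereocentres form at once. The cis C1/C2 relationship follows from the endo rule, and enantiocontrol of this reaction type has closer precedent than the key step chosen here. In predictability of C1 and C2 it is at least equal.
- Weak points: A6 is over-built. Two of its four stereocentres are made only to be destroyed, and both C2 and C3 carry carbons at the wrong oxidation level.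
- The lactone must be reduced, two primary C–O bonds deoxygenated (one beside the crowded C1) and the C4 hydroxyl eliminated toward C3 without aromatisation. This adds five or more steps.
- The dienol must also form with the correct geometry from a benzyl carbon bearing an electron-rich aryl group next to the C8 methoxy group.
- Comparison: the chosen plan is shorter and brings C2, its methyl group and the C3 oxygen in at the oxidation level the target needs.

Key step: step 8

Assumption: the zinc complex of one enantiomer of Boc-valylproline methyl ester is taken to deliver the carbenoid to the enol ether face that leads to 18; that enantiomer is chosen by trial.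

## Route

Step 1
Reactants: 1 syringaldehyde
Product: 2 4-(benzyloxy)-3,5-dimethoxybenzaldehyde
Conditions: BnBr, K2CO3, DMF, 60 °C
Reagents that add atoms: benzyl bromide, BrCc1ccccc1
Why: Williamson etherification of an acidic, hindered phenol; no stereocentre is involved.

Step 2
Reactants: 2 4-(benzyloxy)-3,5-dimethoxybenzaldehyde; 3 Meldrum's acid
Product: 6 3-[4-(benzyloxy)-3,5-dimethoxyphenyl]propanoic acid, via arylidene Meldrum's acid 4 (not isolated), via benzyl Meldrum's acid 5 (not isolated)
Conditions: HCO2H/Et3N (5:2), 95 °C
Reagents that add atoms: none
Why: Knoevenagel condensation, conjugate transfer of hydride from formate, then hydrolysis and decarboxylation in one flask, a known way from aryl aldehydes to 3-arylpropanoic acids. No metal and no H2 are present, so the benzyl ether is safe.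

Step 3
Reactants: 6 3-[4-(benzyloxy)-3,5-dimethoxyphenyl]propanoic acid
Product: 8 6-(benzyloxy)-5,7-dimethoxy-2,3-dihydro-1H-inden-1-one, via acid chloride 7 (not isolated)
Conditions: (COCl)2, cat. DMF, CH2Cl2, 0 °C to rt; then SnCl4, CH2Cl2, −20 °C
Reagents that add atoms: none
Why: Intramolecular Friedel–Crafts acylation at a position para to one methoxy group and ortho to the other. The two ortho positions of the symmetric arene are equivalent, so one indanone forms, and the low temperature spares the benzyl ether.

Step 4
Reactants: 9 4-bromo-2,6-dimethoxyphenol
Product: 10 2-(benzyloxy)-5-bromo-1,3-dimethoxybenzene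
Conditions: BnBr, K2CO3, acetone, reflux
Reagents that add atoms: benzyl bromide, BrCc1ccccc1
Why: Williamson etherification; the aryl bromide is untouched.

Step 5
Reactants: 10 2-(benzyloxy)-5-bromo-1,3-dimethoxybenzene; 8 6-(benzyloxy)-5,7-dimethoxy-2,3-dihydro-1H-inden-1-one
Product: 13 5-(benzyloxy)-3-[4-(benzyloxy)-3,5-dimethoxyphenyl]-4,6-dimethoxy-1H-indene, via aryl Grignard reagent 11 (not isolated), via tertiary indanol 12 (not isolated)
Conditions: Mg, THF, 50 °C; then 8, LaCl3·2LiCl (0.3 equiv), THF, 0 °C; then p-TsOH·H2O (cat.), toluene, 60 °C
Reagents that add atoms: none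
Why: Grignard 1,2-addition, with the oxophilic lanthanum salt suppressing enolisation of the hindered, electron-rich indanone, followed by E1 dehydration of the doubly benzylic tertiary alcohol. Only the CH2 neighbour has hydrogens, so only one alkene can form.

Step 6
Reactants: 13 5-(benzyloxy)-3-[4-(benzyloxy)-3,5-dimethoxyphenyl]-4,6-dimethoxy-1H-indene
Product: 15 racemic 6-(benzyloxy)-1-[4-(benzyloxy)-3,5-dimethoxyphenyl]-5,7-dimethoxy-1,3-dihydro-2H-inden-2-one, via indene oxide 14 (not isolated)
Conditions: DMDO, acetone, −20 °C; evaporate; then BF3·OEt2 (10 mol%), CH2Cl2, −78 °C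
Reagents that add atoms: dimethyldioxirane, CC1(C)OO1
Why: Neutral epoxidation, then Meinwald rearrangement: the Lewis acid opens the epoxide at the doubly benzylic carbon and a 1,2-hydride shift from the neighbouring carbon gives the 2-indanone. The competing carbon shift would contract the ring to a benzocyclobutene and is not expected; the new stereocentre is racemic and is erased in step 7.

Step 7
Reactants: 15 racemic 6-(benzyloxy)-1-[4-(benzyloxy)-3,5-dimethoxyphenyl]-5,7-dimethoxy-1,3-dihydro-2H-inden-2-one
Product: 16 tert-butyl{[5-(benzyloxy)-3-[4-(benzyloxy)-3,5-dimethoxyphenyl]-4,6-dimethoxy-1H-inden-2-yl]oxy}dimethylsilane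
Conditions: TBSOTf, Et3N, CH2Cl2, 0 °C
Reagents that add atoms: tert-butyldimethylsilyl triflate, CC(C)(C)[Si](C)(C)OS(=O)(=O)C(F)(F)F
Why: Soft enolisation and O-silylation under equilibrating conditions. The doubly benzylic α-hydrogen is by far the most acidic, so the tetrasubstituted, aryl-conjugated silyl enol ether should form and the stereocentre of 15 disappears.

Step 8
Reactants: 16 tert-butyl{[5-(benzyloxy)-3-[4-(benzyloxy)-3,5-dimethoxyphenyl]-4,6-dimethoxy-1H-inden-2-yl]oxy}dimethylsilane; 17 1,1-diiodoethane
Product: 18 (1S,1aS,6aS)-3-(benzyloxy)-1a-[4-(benzyloxy)-3,5-dimethoxyphenyl]-6a-[(tert-butyldimethylsilyl)oxy]-2,4-dimethoxy-1-methyl-1,1a,6,6a-tetrahydrocyclopropa[a]indene (cis-fused; methyl on the convex face, cis to aryl and siloxy)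
Conditions: Et2Zn, Boc-Val-Pro-OMe (L,L or D,D, whichever enantiomer leads to 18), CH2Cl2, 0 °C; then 17, −40 °C; then 16, −40 to 0 °C
Reagents that add atoms: none
Why: Proposed new method: the zinc amide formed from Et2Zn and the carbamate N–H of the dipeptide exchanges its remaining ethyl group with 1,1-diiodoethane to give a ligated 1-iodoethylzinc carbenoid, which transfers CH(CH3) to the enol double bond through the concerted, asynchronous butterfly transition state of a Simmons–Smith reaction, forming C1–C2 and C2–C3 in one event. The closest known reactions are the dipeptide-ligated asymmetric methylene transfer to aryl-conjugated silyl enol ethers and the ligand-free ethylidene transfer of Furukawa-type carbenoids to enol ethers; they have not been combined, nor applied to a tetrasubstituted enol ether. The three-membered ring closes by a suprafacial [2+1] addition onto the five-membered ring, which can only give the cis-fused bicyclo[3.1.0] skeleton. C1 and C3 are set together by the face that the chiral zinc complex selects. C2 is set by the orientation of the carbenoid methyl group, expected on the convex side, cis to aryl and siloxy and away from the fold over ring A and the C4 methylene, in line with the tendency of alkylzinc carbenoids to place the alkyl group cis to the oxygen of an enol ether. The step needs chemoselectivity, which the substrate secures because the silyl enol ether is its only alkene and its most electron-rich π bond, facial selectivity, which only the ligand can supply because the two faces are enantiotopic, and a single methyl orientation, because C1 and C3 are erased in step 9 and the configuration at C2 is the product of face and orientation. A non-coordinating solvent and low temperature should keep the Lewis acidic zinc iodide by-products from opening the donor-substituted cyclopropane.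

Step 9
Reactants: 18 (1S,1aS,6aS)-siloxycyclopropane
Product: 20 (3S,4S)-6-(benzyloxy)-4-[4-(benzyloxy)-3,5-dimethoxyphenyl]-5,7-dimethoxy-3-methyl-3,4-dihydronaphthalen-2(1H)-one, via free cyclopropanol 19 (not isolated)
Conditions: TBAF, AcOH (1:1), THF, −20 °C to rt, under argon
Reagents that add atoms: none
Why: Fluoride removes the silyl group and the cyclopropanol undergoes homoketonization, the known base-induced opening that breaks the bond to the carbon best able to carry negative charge; that is the doubly benzylic C1, so the internal C1–C3 bond is cut and the five-membered ring becomes the six-membered ketone, while C2–C3 stays intact. C1 should receive its proton anti to the C2 methyl group both for a free planar carbanion (methyl pseudoaxial to avoid allylic strain with the C1 aryl group) and for a concerted opening with inversion at C1, because the methyl group of 18 is cis to the aryl group; this gives the cis ketone. Acetic acid buffering keeps the ketone from enolising toward C2.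

Step 10
Reactants: 20 (3S,4S)-2-tetralone
Product: 22 (3S,4S)-6-(benzyloxy)-4-[4-(benzyloxy)-3,5-dimethoxyphenyl]-5,7-dimethoxy-3-methyl-3,4-dihydronaphthalen-2-yl trifluoromethanesulfonate, via lithium enolate 21 (not isolated)
Conditions: LiHMDS, THF, −78 °C; then PhNTf2, −78 to 0 °C
Reagents that add atoms: N-phenylbis(trifluoromethanesulfonimide), O=S(=O)(N(c1ccccc1)S(=O)(=O)C(F)(F)F)C(F)(F)F
Why: Enolate O-triflation. Deprotonation of a 2-tetralone goes to the benzylic CH2 (C4 of the target), which is more acidic and less hindered than C2–H, so the double bond is fixed at C3=C4 and C2 is not touched.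

Step 11
Reactants: 22 (3S,4S)-enol triflate
Product: 23 (1S,2S)-7-(benzyloxy)-1-[4-(benzyloxy)-3,5-dimethoxyphenyl]-6,8-dimethoxy-2,3-dimethyl-1,2-dihydronaphthalene
Conditions: MeMgBr, Fe(acac)3 (5 mol%), THF/NMP, −30 °C
Reagents that add atoms: methylmagnesium bromide, C[Mg]Br
Why: Iron-catalysed Kumada-type cross-coupling of an alkenyl triflate with a methyl Grignard reagent, fast at low temperature and tolerant of aryl ethers. The alkene stays where the triflate was and neither stereocentre is involved.

Step 12
Reactants: 23 (1S,2S)-dibenzyl ether
Product: 24 (7S,8S)-8-(4-hydroxy-3,5-dimethoxyphenyl)-1,3-dimethoxy-6,7-dimethyl-7,8-dihydronaphthalen-2-ol (the target; C1 and C2 of ring B both S, aryl and methyl cis)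
Conditions: BCl3, C6HMe5, CH2Cl2, −78 °C; then MeOH, aq. NaHCO3
Reagents that add atoms: none
Why: Lewis acid debenzylation with pentamethylbenzene as a non-basic trap for the benzyl cation. At −78 °C the methyl ethers and the alkene should survive, and no hydrogen is used.

## Compound list

1 | syringaldehyde (4-hydroxy-3,5-dimethoxybenzaldehyde) | COc1cc(C=O)cc(OC)c1O | starting material
2 | 4-(benzyloxy)-3,5-dimethoxybenzaldehyde | COc1cc(C=O)cc(OC)c1OCc1ccccc1 | intermediate
3 | Meldrum's acid (2,2-dimethyl-1,3-dioxane-4,6-dione) | CC1(C)OC(=O)CC(=O)O1 | starting material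
4 | 5-[4-(benzyloxy)-3,5-dimethoxybenzylidene]-2,2-dimethyl-1,3-dioxane-4,6-dione (not isolated) | COc1cc(C=C2C(=O)OC(C)(C)OC2=O)cc(OC)c1OCc1ccccc1 | intermediate
5 | 5-[4-(benzyloxy)-3,5-dimethoxybenzyl]-2,2-dimethyl-1,3-dioxane-4,6-dione (not isolated) | COc1cc(CC2C(=O)OC(C)(C)OC2=O)cc(OC)c1OCc1ccccc1 | intermediate
6 | 3-[4-(benzyloxy)-3,5-dimethoxyphenyl]propanoic acid | COc1cc(CCC(=O)O)cc(OC)c1OCc1ccccc1 | intermediate
7 | 3-[4-(benzyloxy)-3,5-dimethoxyphenyl]propanoyl chloride (not isolated) | COc1cc(CCC(=O)Cl)cc(OC)c1OCc1ccccc1 | intermediate
8 | 6-(benzyloxy)-5,7-dimethoxy-2,3-dihydro-1H-inden-1-one | O=C1CCc2cc(OC)c(OCc3ccccc3)c(OC)c21 | intermediate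
9 | 4-bromo-2,6-dimethoxyphenol | COc1cc(Br)cc(OC)c1O | starting material
10 | 2-(benzyloxy)-5-bromo-1,3-dimethoxybenzene | COc1cc(Br)cc(OC)c1OCc1ccccc1 | intermediate
11 | [4-(benzyloxy)-3,5-dimethoxyphenyl]magnesium bromide (not isolated) | COc1cc([Mg]Br)cc(OC)c1OCc1ccccc1 | intermediate
12 | racemic 6-(benzyloxy)-1-[4-(benzyloxy)-3,5-dimethoxyphenyl]-5,7-dimethoxy-2,3-dihydro-1H-inden-1-ol (not isolated) | COc1cc(C2(O)CCc3cc(OC)c(OCc4ccccc4)c(OC)c32)cc(OC)c1OCc1ccccc1 | intermediate
13 | 5-(benzyloxy)-3-[4-(benzyloxy)-3,5-dimethoxyphenyl]-4,6-dimethoxy-1H-indene | COc1cc(C2=CCc3cc(OC)c(OCc4ccccc4)c(OC)c32)cc(OC)c1OCc1ccccc1 | intermediate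
14 | racemic 2,3-epoxide of indene 13 (not isolated) | COc1cc(C23OC2Cc2cc(OC)c(OCc4ccccc4)c(OC)c23)cc(OC)c1OCc1ccccc1 | intermediate
15 | racemic 6-(benzyloxy)-1-[4-(benzyloxy)-3,5-dimethoxyphenyl]-5,7-dimethoxy-1,3-dihydro-2H-inden-2-one | COc1cc(C2C(=O)Cc3cc(OC)c(OCc4ccccc4)c(OC)c32)cc(OC)c1OCc1ccccc1 | intermediate
16 | tert-butyl{[5-(benzyloxy)-3-[4-(benzyloxy)-3,5-dimethoxyphenyl]-4,6-dimethoxy-1H-inden-2-yl]oxy}dimethylsilane | COc1cc(C2=C(O[Si](C)(C)C(C)(C)C)Cc3cc(OC)c(OCc4ccccc4)c(OC)c23)cc(OC)c1OCc1ccccc1 | intermediate
17 | 1,1-diiodoethane | CC(I)I | starting material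
18 | (1S,1aS,6aS)-3-(benzyloxy)-1a-[4-(benzyloxy)-3,5-dimethoxyphenyl]-6a-[(tert-butyldimethylsilyl)oxy]-2,4-dimethoxy-1-methyl-1,1a,6,6a-tetrahydrocyclopropa[a]indene | COc1cc([C@]23[C@H](C)[C@@]2(O[Si](C)(C)C(C)(C)C)Cc2cc(OC)c(OCc4ccccc4)c(OC)c23)cc(OC)c1OCc1ccccc1 | intermediate
19 | (1S,1aS,6aS)-3-(benzyloxy)-1a-[4-(benzyloxy)-3,5-dimethoxyphenyl]-2,4-dimethoxy-1-methyl-1,1a-dihydrocyclopropa[a]inden-6a(6H)-ol (not isolated) | COc1cc([C@]23[C@H](C)[C@@]2(O)Cc2cc(OC)c(OCc4ccccc4)c(OC)c23)cc(OC)c1OCc1ccccc1 | intermediate
20 | (3S,4S)-6-(benzyloxy)-4-[4-(benzyloxy)-3,5-dimethoxyphenyl]-5,7-dimethoxy-3-methyl-3,4-dihydronaphthalen-2(1H)-one (aryl and methyl cis) | COc1cc([C@H]2c3c(cc(OC)c(OCc4ccccc4)c3OC)CC(=O)[C@H]2C)cc(OC)c1OCc1ccccc1 | intermediate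
21 | lithium (3S,4S)-6-(benzyloxy)-4-[4-(benzyloxy)-3,5-dimethoxyphenyl]-5,7-dimethoxy-3-methyl-3,4-dihydronaphthalen-2-olate (not isolated) | COc1cc([C@H]2c3c(cc(OC)c(OCc4ccccc4)c3OC)C=C([O-])[C@H]2C)cc(OC)c1OCc1ccccc1.[Li+] | intermediate
22 | (3S,4S)-6-(benzyloxy)-4-[4-(benzyloxy)-3,5-dimethoxyphenyl]-5,7-dimethoxy-3-methyl-3,4-dihydronaphthalen-2-yl trifluoromethanesulfonate | COc1cc([C@H]2c3c(cc(OC)c(OCc4ccccc4)c3OC)C=C(OS(=O)(=O)C(F)(F)F)[C@H]2C)cc(OC)c1OCc1ccccc1 | intermediate
23 | (1S,2S)-7-(benzyloxy)-1-[4-(benzyloxy)-3,5-dimethoxyphenyl]-6,8-dimethoxy-2,3-dimethyl-1,2-dihydronaphthalene | COc1cc([C@H]2c3c(cc(OC)c(OCc4ccccc4)c3OC)C=C(C)[C@H]2C)cc(OC)c1OCc1ccccc1 | intermediate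
24 | (7S,8S)-8-(4-hydroxy-3,5-dimethoxyphenyl)-1,3-dimethoxy-6,7-dimethyl-7,8-dihydronaphthalen-2-ol (CNP0141907.1) | COc1cc([C@H]2c3c(cc(OC)c(O)c3OC)C=C(C)[C@H]2C)cc(OC)c1O | target

## Step count and least certain steps

Total steps: 12. Longest linear sequence: 11 steps (steps 1–3 and 5–12, from syringaldehyde 1); step 4 is the only side branch.

**Step 8 (key step, proposed new method).**
- What may go wrong: sluggish transfer of the bulkier ethylidene unit to a hindered tetrasubstituted enol ether; incomplete facial discrimination by the dipeptide; and a mixed methyl orientation. Opposite orientations on the same face give opposite configurations at C2, so a mixture lowers enantiomeric purity directly. Opening of the product by zinc iodide species is a further loss channel.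
- Fallback with known chemistry, from 16: ligand-free ethylidene transfer with Et2Zn and 17 in CH2Cl2 should give racemic cyclopropane, that is 18 together with its mirror image F1.
- Fluoride-induced ring expansion as in step 9 then gives the racemic cis ketone, 20 with its antipode F2. Here the methyl orientation no longer affects optical purity.
- Preparative chromatography on a chiral stationary phase separates the antipodes and returns to the route at 20.

**Step 9.**
- What may go wrong: the opening may stall at the cyclopropanol under buffering. If it is forced with unbuffered fluoride, a long-lived diarylmethyl anion may be protonated with poor facial discrimination, or the ketone may epimerise at C2 through enolisation or autoxidise.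
- Fallback: a two-stage sequence in which the stereochemistry rests on the concerted opening and not on a free carbanion. From 18 the cyclopropanol 19 is isolated (buffered fluoride, low temperature). It is then opened with a catalytic alkoxide in methanol at 0 °C, the classical homoketonization that takes place with inversion at the protonated carbon. In 19 this again places hydrogen anti to the methyl group, and the route is rejoined at 20. No new compound arises.

**Step 6.**
- What may go wrong: oxidation of the very electron-rich arenes by the dioxirane, capture of the epoxide-derived cation by adventitious nucleophiles or by a second alkene molecule, and autoxidation of the acidic C1–H of the product.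
- Fallback, from 13: hydroboration with BH3·THF and oxidation with NaOH/H2O2 should give racemic trans-1-aryl-2-indanol F3, with boron going to the carbon remote from the aryl group. Dess–Martin periodinane then gives 15.

**Step 12.**
- What may go wrong: protonation of the electron-rich styrene by HCl/BCl3 (isomerisation, dimerisation or aromatisation), benzylation of the arenes if trapping is incomplete, or loss of a methyl ether flanking the liberated phenol.
- Fallback: the protecting groups are changed before the alkene exists. From 20, hydrogenolysis (H2, Pd/C, EtOAc) gives diphenol ketone F4.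
- Silylation (TBSOTf, 2,6-lutidine) gives bis-silyl ether F5.
- Enol triflation and iron-catalysed methylation as in steps 10 and 11 give F6 and then F7.
- Buffered fluoride (TBAF, AcOH) releases the phenols under neutral conditions and arrives at 24.

## Further compounds

F1 | step 8 | (1R,1aR,6aR)-enantiomer of siloxycyclopropane 18 | COc1cc([C@@]23[C@@H](C)[C@]2(O[Si](C)(C)C(C)(C)C)Cc2cc(OC)c(OCc4ccccc4)c(OC)c23)cc(OC)c1OCc1ccccc1
F2 | step 8 | (3R,4R)-enantiomer of ketone 20 | COc1cc([C@@H]2c3c(cc(OC)c(OCc4ccccc4)c3OC)CC(=O)[C@@H]2C)cc(OC)c1OCc1ccccc1
F0 | step 9 | none | none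
F3 | step 6 | racemic trans-6-(benzyloxy)-1-[4-(benzyloxy)-3,5-dimethoxyphenyl]-5,7-dimethoxy-2,3-dihydro-1H-inden-2-ol (one enantiomer drawn) | O[C@@H]1Cc2cc(OC)c(OCc3ccccc3)c(OC)c2[C@H]1c1cc(OC)c(OCc2ccccc2)c(OC)c1
F4 | step 12 | (3S,4S)-6-hydroxy-4-(4-hydroxy-3,5-dimethoxyphenyl)-5,7-dimethoxy-3-methyl-3,4-dihydronaphthalen-2(1H)-one | COc1cc([C@H]2c3c(cc(OC)c(O)c3OC)CC(=O)[C@H]2C)cc(OC)c1O
F5 | step 12 | bis(tert-butyldimethylsilyl) ether of F4 | COc1cc([C@H]2c3c(cc(OC)c(O[Si](C)(C)C(C)(C)C)c3OC)CC(=O)[C@H]2C)cc(OC)c1O[Si](C)(C)C(C)(C)C
F6 | step 12 | enol triflate of F5 (double bond toward the benzylic CH2) | COc1cc([C@H]2c3c(cc(OC)c(O[Si](C)(C)C(C)(C)C)c3OC)C=C(OS(=O)(=O)C(F)(F)F)[C@H]2C)cc(OC)c1O[Si](C)(C)C(C)(C)C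
F7 | step 12 | bis(tert-butyldimethylsilyl) ether of target 24 | COc1cc([C@H]2c3c(cc(OC)c(O[Si](C)(C)C(C)(C)C)c3OC)C=C(C)[C@H]2C)cc(OC)c1O[Si](C)(C)C(C)(C)C
A1 | alternative 1 | pinacol boronate of 1-[3-(benzyloxy)-6-(dimethoxymethyl)-2,4-dimethoxyphenyl]-1-[4-(benzyloxy)-3,5-dimethoxyphenyl]propan-2-yl, both stereocentres as drawn | COc1cc([C@@H](c2c(OC)c(OCc3ccccc3)c(OC)cc2C(OC)OC)[C@H](C)B2OC(C)(C)C(C)(C)O2)cc(OC)c1OCc1ccccc1
A2 | alternative 1 | (E)-2-{2-[3-(benzyloxy)-6-(dimethoxymethyl)-2,4-dimethoxyphenyl]ethenyl}-4,4,5,5-tetramethyl-1,3,2-dioxaborolane | COC(OC)c1cc(OC)c(OCc2ccccc2)c(OC)c1/C=C/B1OC(C)(C)C(C)(C)O1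
A3 | alternative 1 | 4-(benzyloxy)-3,5-dimethoxyphenyl trifluoromethanesulfonate | COc1cc(OS(=O)(=O)C(F)(F)F)cc(OC)c1OCc1ccccc1
A4 | alternative 2 | (1S,2S)-7-(benzyloxy)-1-[4-(benzyloxy)-3,5-dimethoxyphenyl]-6,8-dimethoxy-2,3-dimethyl-1,2-dihydronaphthalene (identical with 23) | COc1cc([C@H]2c3c(cc(OC)c(OCc4ccccc4)c3OC)C=C(C)[C@H]2C)cc(OC)c1OCc1ccccc1
A5 | alternative 2 | 2-(benzyloxy)-5-{(E)-1-[3-(benzyloxy)-6-[(Z)-2-bromoprop-1-enyl]-2,4-dimethoxyphenyl]prop-1-enyl}-1,3-dimethoxybenzene (either geometry of the diarylpropene would serve) | COc1cc(/C(=C\C)c2c(OC)c(OCc3ccccc3)c(OC)cc2/C=C(/C)Br)cc(OC)c1OCc1ccccc1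
A6 | alternative 3 | all-cis 1-aryl-4-hydroxytetralin 2,3-fused γ-lactone (bis-benzyl ether), stereocentres as drawn | COc1cc([C@H]2c3c(cc(OC)c(OCc4ccccc4)c3OC)[C@@H](O)[C@H]4C(=O)OC[C@@H]24)cc(OC)c1OCc1ccccc1
A7 | alternative 3 | 4-(benzyloxy)-2-[4-(benzyloxy)-3,5-dimethoxybenzyl]-3,5-dimethoxybenzaldehyde | COc1cc(Cc2c(OC)c(OCc3ccccc3)c(OC)cc2C=O)cc(OC)c1OCc1ccccc1
A8 | alternative 3 | furan-2(5H)-one | O=C1C=CCO1
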